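Everything rests on cutting ring B at C6–C11 and C7–C8. Ring B (C6–C11) carries its oxygen at C9, 1,4 to the quaternary spiro atom C6. That is the pattern a 2-silyloxybutadiene leaves when it adds across an exocyclic C6=C7 enone of ring A. One catalytic enantioselective Diels–Alder reaction thus builds ring B, the spiro stereocentre and a C9=C10 silyl enol ether that later steers chlorine to C10. The dienophile is an achiral, cross-conjugated α-methylene vinylogous ester made from dimedone. Its C1 carbonyl activates the alkene and later becomes C1=CH2, and its C3 alkoxy group is the masked C3 carbinol.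

Key step: step 5

Numbering: ring A = C1(=CH2), C2, C3(OH), C4(Br), C5(Me2), C6(spiro); ring B = C6, C7, C8, C9(Me,OH), C10(Cl), C11. Compounds 3–6 carry the same ring A numbers. The target is (3R,4S,6S,9R,10S). The CIP label of C6 switches between R and S along the route only because the ranking of C1 and C5 changes; its geometry is never touched.

Assumption: the sense of induction in step 5 is assigned from the usual binding picture of this catalyst class and would be verified by anomalous-dispersion X-ray analysis of 12 or 24; the mirror-image catalyst from (R)-α,α-diphenylprolinol is equally available.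

Step 1
Reactants: 1 dimedone (5,5-dimethylcyclohexane-1,3-dione); 2 2-methylpropan-1-ol
Product: 3 3-isobutoxy-5,5-dimethylcyclohex-2-en-1-one
Conditions: TsOH·H2O (cat.), toluene, reflux, Dean–Stark
Reagents that add atoms: none
Why: Acid-catalysed condensation of the enolised 1,3-diketone with an alcohol under azeotropic water removal is the standard vinylogous esterification, and the symmetry of 1 allows only one product.

Step 2
Reactants: 3 3-isobutoxy-5,5-dimethylcyclohex-2-en-1-one
Product: 4 (±)-6-[(dimethylamino)methyl]-3-isobutoxy-5,5-dimethylcyclohex-2-en-1-one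
Conditions: LiN(iPr)2, THF, −78 °C; CH2=NMe2+ I−, −78 °C → rt
Reagents that add atoms: dimethylmethyleneiminium iodide, C=[N+](C)C.[I-]
Why: Kinetic deprotonation of a 3-alkoxyenone takes place at the α′ carbon C6 and the small iminium salt traps this enolate in a Mannich reaction, the racemic C6 centre being erased in the next step.

Step 3
Reactants: 4 (±)-6-[(dimethylamino)methyl]-3-isobutoxy-5,5-dimethylcyclohex-2-en-1-one
Product: 6 3-isobutoxy-5,5-dimethyl-6-methylenecyclohex-2-en-1-one, via trimethylammonium iodide 5 (not isolated)
Conditions: MeI, Et2O, rt; then aq NaHCO3, CH2Cl2, rt; used fresh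
Reagents that add atoms: none
Why: N-Methylation turns the amine into a leaving group β to the C1 carbonyl so that mild base triggers E1cB elimination to the exocyclic enone, which cannot isomerise into the ring (C5 is quaternary) and whose dimerisation is slowed by the neighbouring gem-dimethyl group.

Step 4
Reactants: 7 methyl vinyl ketone
Product: 8 2-(tert-butyldimethylsilyloxy)buta-1,3-diene
Conditions: TBSOTf, Et3N, Et2O, 0 °C → rt
Reagents that add atoms: tert-butyldimethylsilyl trifluoromethanesulfonate, CC(C)(C)[Si](C)(C)OS(=O)(=O)C(F)(F)F
Why: Soft enolisation of an enone with a silyl triflate and a tertiary amine is the standard preparation of 2-silyloxybutadienes, and only the methyl group of 7 can be deprotonated.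

Step 5
Reactants: 6 3-isobutoxy-5,5-dimethyl-6-methylenecyclohex-2-en-1-one; 8 2-(tert-butyldimethylsilyloxy)buta-1,3-diene
Product: 9 (6R)-9-(tert-butyldimethylsilyloxy)-3-isobutoxy-5,5-dimethylspiro[5.5]undeca-2,9-dien-1-one
Conditions: (S)-3,3-diphenyl-1-(2-methylphenyl)tetrahydro-1H,3H-pyrrolo[1,2-c][1,3,2]oxazaborole (20 mol %, from (S)-α,α-diphenylprolinol and o-tolylboronic acid, toluene, reflux, −H2O), HN(SO2CF3)2 (17 mol %), 8 (2 equiv), CH2Cl2, −78 → −40 °C; Et3N quench at −78 °C
Reagents that add atoms: none
Why: The cationic boron Lewis acid binds the C1 carbonyl oxygen, the most basic site of 6, and lowers the LUMO of the cross-conjugated C6=C7 bond, so that 8 adds in a concerted but asynchronous [4+2] in which C8–C7 bonding runs ahead of C11–C6 bonding. The closest known reaction type is the acid-catalysed Diels–Alder spiroannulation of exocyclic α-methylene cycloalkanones by 2-substituted butadienes, which also exists in enantioselective form, and oxazaborolidinium bis(triflyl)imides are established catalysts for 2-silyloxybutadienes. Ring B closes by an intermolecular [4+2] cycloaddition, suprafacial on both partners, with both new bonds ending on the former exocyclic alkene so that C6 becomes the spiro atom. C6 is the only new stereocentre and is controlled by the catalyst: boron sits on the oxygen lone pair syn to C2–H, the neighbouring phenyl group then lies over the Si face of C6, and the diene takes the open Re face to give 6R (no endo or exo issue arises because the diene termini are unsubstituted). The step needs para regioselectivity, secured by the large HOMO coefficient at the CH2 next to the silyloxy carbon meeting the β-carbon C7, and chemoselectivity for C6=C7 over C2=C3, secured because the latter is donor-substituted and trisubstituted. C6 keeps its configuration only while the enol ether sits at C9=C10 and not at C9=C8, so slightly less acid than oxazaborolidine is used and the run is quenched cold with Et3N to prevent hydrolysis or migration of the enol ether.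

Step 6
Reactants: 9 (6R)-9-(tert-butyldimethylsilyloxy)-3-isobutoxy-5,5-dimethylspiro[5.5]undeca-2,9-dien-1-one
Product: 11 (6R,10S)-10-chloro-3-isobutoxy-5,5-dimethylspiro[5.5]undec-2-ene-1,9-dione (Cl equatorial and cis to C5), via C10-epimeric chloroketone 10 (not isolated)
Conditions: NCS (1.0 equiv), THF, −78 → 0 °C; aqueous work-up; then Et3N (cat.), CH2Cl2, rt
Reagents that add atoms: N-chlorosuccinimide, O=C1CCC(=O)N1Cl
Why: Electrophilic α-chlorination of a silyl enol ether puts chlorine regiospecifically on the enol carbon C10 (the push–pull C2=C3 bond is far less nucleophilic), and amine-catalysed enolisation then funnels both C10 epimers to the thermodynamic one, in which ring B keeps the bulky C5 equatorial and C1 axial and chlorine is equatorial, because the other epimer would hold chlorine 1,3-diaxial to C1.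

Step 7
Reactants: 11 (6R,10S)-10-chloro-3-isobutoxy-5,5-dimethylspiro[5.5]undec-2-ene-1,9-dione
Product: 12 (6R,9R,10S)-10-chloro-9-hydroxy-3-isobutoxy-5,5,9-trimethylspiro[5.5]undec-2-en-1-one
Conditions: MeMgBr (1.3 equiv), Et2O/toluene, −78 °C; cold aq NH4Cl
Reagents that add atoms: methylmagnesium bromide, C[Mg]Br
Why: In this Grignard 1,2-addition to an α-chloro ketone the reagent takes the far more electrophilic C9 ketone and leaves the hindered vinylogous ester carbonyl alone, and it arrives along the equatorial trajectory on the face of the axial C10–H (the usual preference of methyl Grignard reagents, reinforced by magnesium bridging the oxygen and the equatorial chlorine), so that methyl ends equatorial and the C9 hydroxyl axial and cis to chlorine.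

Step 8
Reactants: 13 (tributylstannyl)methanol; 14 ethyl vinyl ether
Product: 15 tributyl[(1-ethoxyethoxy)methyl]stannane
Conditions: PPTS (cat.), CH2Cl2, 0 °C → rt
Reagents that add atoms: none
Why: Acid-catalysed addition of an alcohol to an enol ether gives the mixed acetal, a standard protection that survives tin–lithium exchange and falls off in dilute acid.

Step 9
Reactants: 12 (6R,9R,10S)-10-chloro-9-hydroxy-3-isobutoxy-5,5,9-trimethylspiro[5.5]undec-2-en-1-one; 15 tributyl[(1-ethoxyethoxy)methyl]stannane
Product: 19 (6R,9R,10S)-10-chloro-9-hydroxy-1-(hydroxymethyl)-5,5,9-trimethylspiro[5.5]undec-1-en-3-one, via alkoxymethyllithium 16 (not isolated), via alkoxymethylcerium dichloride 17 (not isolated), via C1 tertiary carbinol 18 (not isolated)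
Conditions: 15, n-BuLi, THF, −78 °C; CeCl3, −78 °C; then 12 (pre-treated with n-BuLi, 1.0 equiv, −78 °C), −78 → −30 °C; then 1 M HCl, THF, 0 °C → rt
Reagents that add atoms: water, O
Why: Tin–lithium exchange gives the α-alkoxymethyl carbanion, its weakly basic cerium derivative adds 1,2 to the hindered and enolisable C1 carbonyl, and aqueous acid then ionises the tertiary allylic alcohol, hydrolyses the oxocarbenium ion at C3 (Stork–Danheiser transposition) and cleaves the acetal in the same pot, the transient C1 carbinol centre being destroyed and no other stereocentre touched.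

Step 10
Reactants: 19 (6R,9R,10S)-10-chloro-9-hydroxy-1-(hydroxymethyl)-5,5,9-trimethylspiro[5.5]undec-1-en-3-one
Product: 20 [(6R,9R,10S)-10-chloro-9-hydroxy-5,5,9-trimethyl-3-oxospiro[5.5]undec-1-en-1-yl]methyl methyl carbonate
Conditions: ClCO2Me, pyridine, CH2Cl2, 0 °C
Reagents that add atoms: methyl chloroformate, COC(=O)Cl
Why: Acylation with a chloroformate is selective for the primary allylic alcohol over the hindered tertiary C9 hydroxyl, and the carbonate, which has no α-hydrogen, serves first as protecting group and later as leaving group.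

Step 11
Reactants: 20 [(6R,9R,10S)-10-chloro-9-hydroxy-5,5,9-trimethyl-3-oxospiro[5.5]undec-1-en-1-yl]methyl methyl carbonate
Product: 23 [(6S,9R,10S)-4-bromo-10-chloro-9-hydroxy-5,5,9-trimethyl-3-oxospiro[5.5]undec-1-en-1-yl]methyl methyl carbonate as a mixture of C4 epimers, via bis(trimethylsilyl) dienol ether 21 (not isolated), via C9 silyl ether of the bromoenone 22 (not isolated)
Conditions: LiN(iPr)2 (2.3 equiv), TMSCl, THF, −78 °C; NBS, THF, −78 → 0 °C; then 0.5 M HCl, THF, 0 °C
Reagents that add atoms: N-bromosuccinimide, O=C1CCC(=O)N1Br
Why: Kinetic deprotonation of a cyclohexenone occurs at the α′ carbon C4 (as known for 5,5-dimethylcyclohexenones), the cross-conjugated silyl dienol ether is brominated by NBS at C4 and dilute acid removes the transient C9 silyl ether, while the ring B stereocentres are too remote to bias C4, so both equatorial-bromide epimers are expected, which is acceptable because C4 is stereolabile and is fixed in step 12.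

Step 12
Reactants: 23 [(6S,9R,10S)-4-bromo-10-chloro-9-hydroxy-5,5,9-trimethyl-3-oxospiro[5.5]undec-1-en-1-yl]methyl methyl carbonate (C4 epimers)
Product: 24 [(3R,4S,6S,9R,10S)-4-bromo-10-chloro-3,9-dihydroxy-5,5,9-trimethylspiro[5.5]undec-1-en-1-yl]methyl methyl carbonate
Conditions: RuCl(p-cymene)[(S,S)-TsNCH(Ph)CH(Ph)NH2] (5 mol %), HCO2H/Et3N (5:2), CH2Cl2, 30 °C
Reagents that add atoms: none
Why: This is a Noyori–Ikariya asymmetric transfer hydrogenation with dynamic kinetic resolution, known to turn cyclic α-halo ketones into cis-halohydrins: the C4 epimers interconvert through the enol in HCO2H/Et3N (C5 has no hydrogen, so no elimination), the (S,S)-catalyst places the alkenyl arm C2 where an aryl group normally sits and delivers hydride to the C3 face that gives 3R, and only the 4S epimer can accept it on the face anti to its axial C5 methyl group, so C3 and C4 are set together as the cis (3R,4S) bromohydrin while 1,4-reduction is blocked by the fully substituted C1.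

Step 13
Reactants: 24 [(3R,4S,6S,9R,10S)-4-bromo-10-chloro-3,9-dihydroxy-5,5,9-trimethylspiro[5.5]undec-1-en-1-yl]methyl methyl carbonate
Product: 25 (3R,4S,6S,9R,10S)-4-bromo-10-chloro-5,5,9-trimethyl-1-methylidenespiro[5.5]undecane-3,9-diol (target)
Conditions: Pd(OAc)2 (5 mol %), PBu3 (10 mol %), HCO2H, Et3N, THF, rt → 40 °C
Reagents that add atoms: none
Why: In this palladium-catalysed formate hydrogenolysis of an allylic carbonate (Tsuji reduction) zerovalent palladium ionises the primary carbonate, the σ-allyl formate complex carries palladium on the unhindered CH2 terminus and passes hydride with loss of CO2 to the inner terminus C2, which gives the exocyclic C1=CH2 alkene, while free hydroxyl groups are no leaving groups, the cis bromohydrin cannot close to an epoxide and the neopentyl secondary C–Br and the C–Cl bonds resist oxidative addition under these conditions.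

Compound list
1 | dimedone (5,5-dimethylcyclohexane-1,3-dione) | O=C1CC(=O)CC(C)(C)C1 | starting material
2 | 2-methylpropan-1-ol | CC(C)CO | starting material
3 | 3-isobutoxy-5,5-dimethylcyclohex-2-en-1-one | O=C1C=C(OCC(C)C)CC(C)(C)C1 | intermediate
4 | (±)-6-[(dimethylamino)methyl]-3-isobutoxy-5,5-dimethylcyclohex-2-en-1-one | CN(C)CC1C(=O)C=C(OCC(C)C)CC1(C)C | intermediate
5 | [(4-isobutoxy-6,6-dimethyl-2-oxocyclohex-3-en-1-yl)methyl]trimethylammonium iodide | C[N+](C)(C)CC1C(=O)C=C(OCC(C)C)CC1(C)C.[I-] | intermediate (not isolated)
6 | 3-isobutoxy-5,5-dimethyl-6-methylenecyclohex-2-en-1-one | C=C1C(=O)C=C(OCC(C)C)CC1(C)C | intermediate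
7 | methyl vinyl ketone | C=CC(C)=O | starting material
8 | 2-(tert-butyldimethylsilyloxy)buta-1,3-diene | C=CC(=C)O[Si](C)(C)C(C)(C)C | intermediate
9 | (6R)-9-(tert-butyldimethylsilyloxy)-3-isobutoxy-5,5-dimethylspiro[5.5]undeca-2,9-dien-1-one | O=C1C=C(OCC(C)C)CC(C)(C)[C@]12CCC(O[Si](C)(C)C(C)(C)C)=CC2 | intermediate
10 | (6R,10R)-10-chloro-3-isobutoxy-5,5-dimethylspiro[5.5]undec-2-ene-1,9-dione (Cl cis to C1) | O=C1C=C(OCC(C)C)CC(C)(C)[C@]12CCC(=O)[C@H](Cl)C2 | intermediate (not isolated)
11 | (6R,10S)-10-chloro-3-isobutoxy-5,5-dimethylspiro[5.5]undec-2-ene-1,9-dione (Cl cis to C5) | O=C1C=C(OCC(C)C)CC(C)(C)[C@]12CCC(=O)[C@@H](Cl)C2 | intermediate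
12 | (6R,9R,10S)-10-chloro-9-hydroxy-3-isobutoxy-5,5,9-trimethylspiro[5.5]undec-2-en-1-one | O=C1C=C(OCC(C)C)CC(C)(C)[C@]12CC[C@@](C)(O)[C@@H](Cl)C2 | intermediate
13 | (tributylstannyl)methanol | CCCC[Sn](CCCC)(CCCC)CO | starting material
14 | ethyl vinyl ether | C=COCC | starting material
15 | tributyl[(1-ethoxyethoxy)methyl]stannane | CCCC[Sn](CCCC)(CCCC)COC(C)OCC | intermediate
16 | (1-ethoxyethoxy)methyllithium | [Li]COC(C)OCC | intermediate (not isolated)
17 | [(1-ethoxyethoxy)methyl]cerium dichloride | Cl[Ce](Cl)COC(C)OCC | intermediate (not isolated)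
18 | (6R,9R,10S)-10-chloro-1-[(1-ethoxyethoxy)methyl]-3-isobutoxy-5,5,9-trimethylspiro[5.5]undec-2-ene-1,9-diol (C1 and acetal centres undefined) | CCOC(C)OCC1(O)C=C(OCC(C)C)CC(C)(C)[C@]12CC[C@@](C)(O)[C@@H](Cl)C2 | intermediate (not isolated)
19 | (6R,9R,10S)-10-chloro-9-hydroxy-1-(hydroxymethyl)-5,5,9-trimethylspiro[5.5]undec-1-en-3-one | OCC1=CC(=O)CC(C)(C)[C@]12CC[C@@](C)(O)[C@@H](Cl)C2 | intermediate
20 | [(6R,9R,10S)-10-chloro-9-hydroxy-5,5,9-trimethyl-3-oxospiro[5.5]undec-1-en-1-yl]methyl methyl carbonate | COC(=O)OCC1=CC(=O)CC(C)(C)[C@]12CC[C@@](C)(O)[C@@H](Cl)C2 | intermediate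
21 | C3 trimethylsilyl dienol ether (C1=C2, C3=C4) and C9 trimethylsilyl ether of 20, ring B centres as in 20 | COC(=O)OCC1=CC(O[Si](C)(C)C)=CC(C)(C)[C@]12CC[C@@](C)(O[Si](C)(C)C)[C@@H](Cl)C2 | intermediate (not isolated)
22 | C9 trimethylsilyl ether of 23, C4 epimers | COC(=O)OCC1=CC(=O)C(Br)C(C)(C)[C@]12CC[C@@](C)(O[Si](C)(C)C)[C@@H](Cl)C2 | intermediate (not isolated)
23 | [(6S,9R,10S)-4-bromo-10-chloro-9-hydroxy-5,5,9-trimethyl-3-oxospiro[5.5]undec-1-en-1-yl]methyl methyl carbonate, C4 epimers | COC(=O)OCC1=CC(=O)C(Br)C(C)(C)[C@]12CC[C@@](C)(O)[C@@H](Cl)C2 | intermediate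
24 | [(3R,4S,6S,9R,10S)-4-bromo-10-chloro-3,9-dihydroxy-5,5,9-trimethylspiro[5.5]undec-1-en-1-yl]methyl methyl carbonate | COC(=O)OCC1=C[C@@H](O)[C@@H](Br)C(C)(C)[C@]12CC[C@@](C)(O)[C@@H](Cl)C2 | intermediate
25 | (3R,4S,6S,9R,10S)-4-bromo-10-chloro-5,5,9-trimethyl-1-methylidenespiro[5.5]undecane-3,9-diol | C=C1C[C@@H](O)[C@@H](Br)C(C)(C)[C@]12CC[C@@](C)(O)[C@@H](Cl)C2 | target

Total step count: 13. Longest linear sequence: 11 steps (steps 1, 2, 3, 5, 6, 7, 9, 10, 11, 12, 13).

Steps most likely to fail

Step 5.
- **What may go wrong:** The donor-substituted carbonyl may be activated too weakly for turnover at low temperature. The catalyst may discriminate the two faces of C6=C7 poorly, because its organising contact lies on the C2–H side of the carbonyl. Adventitious acid may hydrolyse or shift the enol ether, which erases or racemises the only stereocentre.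
- **Fallback:** Move the asymmetric induction from the cycloaddition to a desymmetrising enolisation.
- **Course:** Setting out again from 6 and 8, an achiral Lewis acid (Me2AlCl, CH2Cl2, −78 → 0 °C) or simple heating gives the racemic adduct F1. Dilute HCl in THF hydrolyses it to 3-isobutoxy-5,5-dimethylspiro[5.5]undec-2-ene-1,9-dione F2, which is achiral because the two arms of ring B are now identical.
- **Desymmetrisation:** Enantioselective deprotonation uses lithium (R,R)-bis(1-phenylethyl)amide with LiCl and TMSCl present (THF, −100 → −78 °C). This is a known desymmetrisation of 4-substituted and 4,4-disubstituted cyclohexanones. It removes one of the two enantiotopic axial α-hydrogens and should give the (6R)-trimethylsilyl enol ether F3.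
- **Choice of amide:** This amide enantiomer is the one that leads to the (S)-enol silane of 4-tert-butylcyclohexanone, the spatial counterpart of F3 with C5 in the place of tert-butyl.
- **Return:** NCS and amine equilibration as in step 6 bring the material back to the route at 11.

Step 12.
- **What may go wrong:** Enolisation at the neopentyl C4 may be slower than hydride transfer. The process would then degenerate into a kinetic resolution or let the mismatched epimer leak through. Reductive loss of bromine may also compete.
- **Fallback:** Give up catalyst control and use substrate control with recycling.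
- **Course:** Setting out from 23, i-Bu2AlH (1.1 equiv, CH2Cl2, −78 °C) reduces each C4 epimer from the face opposite its own axial C5 methyl group. This gives 24 together with its ring A diastereomer, the (3S,4R)-cis-bromohydrin F4, and the two are separated by chromatography.
- **Recycling and return:** F4 is oxidised back with Dess–Martin periodinane to the 4R component of 23, re-equilibrated at C4 with Et3N and resubmitted. The route is rejoined at 24.

Step 9.
- **What may go wrong:** Steric shielding of C1 by the spiro centre and the gem-dimethyl group may stop the addition. Deprotonation at C4 or thermal decay of the carbanion would then take over.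
- **Fallback:** Replace carbanion addition by carbonyl methylenation followed by oxidation.
- **Course:** Setting out from 12, Tebbe methylenation uses Cp2Ti(μ-Cl)(μ-CH2)AlMe2 (excess to cover the free hydroxyl, toluene/THF, −40 °C → rt). This reagent converts hindered ketones and ester-type carbonyls without enolisation, and should give the 1-methylidene dienol ether F5.
- **Oxidation and return:** m-CPBA in NaHCO3-buffered CH2Cl2 at 0 °C then attacks the terminal C1=CH2 bond of the dienol ether, as known for steroidal 3-alkoxy-3,5-dienes that give 6-hydroxy-4-en-3-ones. Mild aqueous acid releases the enone, so the route is rejoined at 19.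

Further compounds
F1 | step 5 | racemic 9-(tert-butyldimethylsilyloxy)-3-isobutoxy-5,5-dimethylspiro[5.5]undeca-2,9-dien-1-one | O=C1C=C(OCC(C)C)CC(C)(C)C12CCC(O[Si](C)(C)C(C)(C)C)=CC2
F2 | step 5 | 3-isobutoxy-5,5-dimethylspiro[5.5]undec-2-ene-1,9-dione (achiral) | O=C1C=C(OCC(C)C)CC(C)(C)C12CCC(=O)CC2
F3 | step 5 | (6R)-3-isobutoxy-5,5-dimethyl-9-(trimethylsilyloxy)spiro[5.5]undeca-2,9-dien-1-one | O=C1C=C(OCC(C)C)CC(C)(C)[C@]12CCC(O[Si](C)(C)C)=CC2
F4 | step 12 | [(3S,4R,6S,9R,10S)-4-bromo-10-chloro-3,9-dihydroxy-5,5,9-trimethylspiro[5.5]undec-1-en-1-yl]methyl methyl carbonate | COC(=O)OCC1=C[C@H](O)[C@H](Br)C(C)(C)[C@]12CC[C@@](C)(O)[C@@H](Cl)C2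
F5 | step 9 | (6R,9R,10S)-10-chloro-3-isobutoxy-5,5,9-trimethyl-1-methylidenespiro[5.5]undec-2-en-9-ol | C=C1C=C(OCC(C)C)CC(C)(C)[C@]12CC[C@@](C)(O)[C@@H](Cl)C2
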